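**Assumption:** the target has no stereocentre (it is achiral), so no stereocontrol is needed; the side chain is read as n-henicosyl (C21), giving C29H50O3.

## Retrosynthetic overview (listed from the building-block end)

1. Chain: docos-1-ene 1 is cleaved through its ozonide 2 to henicosanal 3 (the C22 alkene minus its terminal carbon gives the C21 acyl donor).
2. Key disconnection, ring C3–C1′: aldehyde 3 is used as an acyl-anion (d1) equivalent, a photogenerated nucleophilic acyl radical, and added to the electrophilic ring C–H of quinone 4 to give acylhydroquinone 5. This is a Stetter-type union of two natively electrophilic carbons, done directly on the unprotected quinone.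
3. Endgame: ArC(=O)R of 5 is reduced to ArCH2R (hydroquinone 6) and reoxidised to the target quinone 7.
4. Rings: none is formed; the six-membered ring is carried through intact from purchased 4.

## Route

**Step 1**
Reactants: 1 docos-1-ene
Product: 3 henicosanal, via secondary ozonide 2 (not isolated)
Conditions: O3/O2, CH2Cl2–hexane, −20 °C; N2 purge; then PPh3 (1.1 equiv), −20 °C → rt
Reagents that add atoms: ozone, [O-][O+]=O
Why: Ozonolysis (Criegee mechanism) with reductive work-up removes only the terminal =CH2 carbon, so the C22 alkene gives the C21 aldehyde without over-oxidation; no stereocentre is involved.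

**Step 2**
Reactants: 3 henicosanal; 4 2-methoxy-5-methyl-1,4-benzoquinone
Product: 5 1-(2,5-dihydroxy-3-methoxy-6-methylphenyl)henicosan-1-one
Conditions: hν (350 nm, Pyrex), Ph2CO (20 mol %), degassed PhH, equimolar 3 and 4, rt, Ar, 2–4 d
Reagents that add atoms: none
Why: Benzophenone-sensitised photoacylation of a quinone (photo-Friedel–Crafts, a radical Stetter-type hydroacylation) in which triplet benzophenone abstracts the formyl H of 3 to give a nucleophilic acyl radical that serves as the acyl-anion equivalent, adds at the free CH of the methyl-bearing enone rather than at the donor-substituted methoxy enol-ether carbon, and after H-return from the ketyl radical and enolisation gives the hydrogen-bonded, photostable acylhydroquinone as a 1:1 adduct that keeps every atom of 3 and 4, with benzophenone regenerated; no stereocentre is formed.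

**Step 3**
Reactants: 5 1-(2,5-dihydroxy-3-methoxy-6-methylphenyl)henicosan-1-one
Product: 7 3-henicosyl-5-methoxy-2-methylcyclohexa-2,5-diene-1,4-dione, via alkylhydroquinone 6 (not isolated)
Conditions: Et3SiH (4 equiv), TFA/CH2Cl2 (1:1), 0 → 40 °C, Ar; evaporate; then FeCl3·6H2O (2.5 equiv), THF/H2O, rt, 30 min
Reagents that add atoms: none
Why: Ionic hydrogenation (Kursanov–Parnes) takes the electron-rich o-hydroxyaryl ketone through its benzylic (o-quinone-methide-type) cation to CH2 without touching the OMe group, and the air-sensitive hydroquinone is oxidised at once by Fe(III) (two-electron hydroquinone-to-quinone oxidation); no stereocentre is formed.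

## Compound list

1 | docos-1-ene; achiral | CCCCCCCCCCCCCCCCCCCCC=C | starting material
2 | secondary ozonide = 3-icosyl-1,2,4-trioxolane; racemic; not isolated | CCCCCCCCCCCCCCCCCCCCC1OCOO1 | intermediate
3 | henicosanal; achiral | CCCCCCCCCCCCCCCCCCCCC=O | intermediate
4 | 2-methoxy-5-methyl-1,4-benzoquinone (2-methoxy-5-methylcyclohexa-2,5-diene-1,4-dione); achiral | COC1=CC(=O)C(C)=CC1=O | starting material
5 | 1-(2,5-dihydroxy-3-methoxy-6-methylphenyl)henicosan-1-one; achiral | CCCCCCCCCCCCCCCCCCCCC(=O)c1c(C)c(O)cc(OC)c1O | intermediate
6 | alkylhydroquinone = 3-henicosyl-5-methoxy-2-methylbenzene-1,4-diol; achiral; not isolated | CCCCCCCCCCCCCCCCCCCCCc1c(C)c(O)cc(OC)c1O | intermediate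
7 | 3-henicosyl-5-methoxy-2-methylcyclohexa-2,5-diene-1,4-dione; achiral | CCCCCCCCCCCCCCCCCCCCCC1=C(C)C(=O)C=C(OC)C1=O | target

## Summary

Total step count: 3. Longest linear sequence: 3 steps (1 → 3 → 5 → 7).

**Steps most likely to fail, in order: step 2, step 3, step 1.**

Step 2 is the main risk: hydrogen abstraction may be inefficient at equimolar loading, acylation may occur on oxygen, or the regiochemistry may not hold. The fallback sets out from quinone 4 and inverts the polarity of the ring carbon instead of that of the aldehyde carbon. Conjugate addition of HBr (HBr/AcOH, CHCl3, 0 °C) should place bromine on the same electrophilic carbon and give 3-bromo-5-methoxy-2-methylbenzene-1,4-diol F1. MOMCl/i-Pr2NEt (CH2Cl2) then gives 1-bromo-3-methoxy-2,5-bis(methoxymethoxy)-6-methylbenzene F2. Br/Li exchange (n-BuLi, THF, −78 °C) and addition of the aryllithium to aldehyde 3 give racemic 1-[3-methoxy-2,5-bis(methoxymethoxy)-6-methylphenyl]henicosan-1-ol F3. Et3SiH/TFA (CH2Cl2, 0 °C → rt) then removes the benzylic hydroxyl and both MOM groups in one operation, the silane reducing the released methoxymethyl cations so that they cannot alkylate the ring. This delivers hydroquinone 6, where the route is rejoined and finished by the FeCl3 oxidation of step 3.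

Step 3 may stall because the ketone is hydrogen-bonded and flanked by two ortho substituents, or the electron-rich ring may suffer in warm TFA. The fallback sets out from 5: NaBH4 (THF/MeOH, 0 °C) gives racemic 3-(1-hydroxyhenicosyl)-5-methoxy-2-methylbenzene-1,4-diol F4. Its benzylic C–O bond is then cleaved by catalytic hydrogenolysis (H2, 10% Pd/C, EtOAc/AcOH, rt) instead of by a carbocation/hydride-transfer sequence. This returns to the route at hydroquinone 6, which is oxidised to 7 as before.

Step 1 may suffer from crystallisation of 1 out of cold CH2Cl2, incomplete ozonide reduction, or air oxidation of the aldehyde. The fallback sets out from 1: Upjohn dihydroxylation (cat. K2OsO2(OH)4, NMO, THF/t-BuOH/H2O, 40 °C) gives racemic docosane-1,2-diol F5. Glycol cleavage (NaIO4, THF/H2O, rt) then returns to the route at aldehyde 3.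

## Further compounds

F1 | step 2 | 3-bromo-5-methoxy-2-methylbenzene-1,4-diol | COc1cc(O)c(C)c(Br)c1O
F2 | step 2 | 1-bromo-3-methoxy-2,5-bis(methoxymethoxy)-6-methylbenzene | COCOc1cc(OC)c(OCOC)c(Br)c1C
F3 | step 2 | 1-[3-methoxy-2,5-bis(methoxymethoxy)-6-methylphenyl]henicosan-1-ol (racemic) | CCCCCCCCCCCCCCCCCCCCC(O)c1c(C)c(OCOC)cc(OC)c1OCOC
F4 | step 3 | 3-(1-hydroxyhenicosyl)-5-methoxy-2-methylbenzene-1,4-diol (racemic) | CCCCCCCCCCCCCCCCCCCCC(O)c1c(C)c(O)cc(OC)c1O
F5 | step 1 | docosane-1,2-diol (racemic) | CCCCCCCCCCCCCCCCCCCCC(O)CO
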